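## Structural features

The target is an indole: a benzene ring (ring A: C3a, C4, C5, C6, C7, C7a) fused through the C3a–C7a bond to a pyrrole ring (ring B: N1, C2, C3, C3a, C7a). Ring B carries a methyl group on N1, a bromine on C2 and a CH2–N(CH3)2 N-oxide arm on C3, and ring A carries bromine on the adjacent carbons C5 and C6 and hydrogen on C4 and C7. The molecule has no stereocentre; the only stereocentres of the plan are the adjacent ring-fusion carbons C3a and C7a of a transient cis-fused intermediate, and both are erased on aromatisation. Four groups are fragile: the benzylic-type amine oxide (easily reduced, prone to Meisenheimer rearrangement when heated), the gramine unit C3–CH2–N (expelled as an iminium ion when an electrophile attacks C3), the 2-bromoindole (hydrolysed to an oxindole by strong aqueous acid) and the three C–Br bonds (lost to zerovalent palladium, organolithium reagents, dissolving metals or hydrogenolysis). The real difficulty is regiochemical: an indole brominates first at C3 and then unselectively in ring A, so the vicinal C5/C6 dibromide and the C2 bromide beside a basic side chain must be placed by design. The key step uses the fact that C4(H)–C5(Br)–C6(Br)–C7(H) is a symmetric four-carbon unit that maps onto the diene of 3,4-dibromothiophene 1,1-dioxide. Ring A can therefore be annulated onto a five-membered nitrogen ring across the future C3a–C7a bond, with both bromines in place and no question of orientation.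

## Logic of the disconnections

14 ⇒ 13. The N–O bond is cut first. The amine oxide is the most labile function, and oxygen transfer to a tertiary aliphatic amine is selective, so it belongs at the end. The gain is that every earlier step handles an ordinary tertiary amine. The forward step must choose the aliphatic nitrogen over the indole π bond and the product must be isolated cold.

13 ⇒ 12. The C2–Br bond is cut. With C3 occupied, C2 is the only open position of ring B, so an electrophilic bromination has one place to go. This reduces the problem to the ring A dibromide. The forward step must not brominate the side-chain nitrogen or displace the aminomethyl group from C3, hence the amine is protonated first.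

12 ⇒ 10 + 11. The C3–CH2 bond is cut in the Mannich sense. C3 of 10 is its natural nucleophilic site and 11 delivers the whole side chain at the right oxidation level. The basic nitrogen disappears from all earlier intermediates. The forward step needs a preformed iminium ion because two bromines lower the nucleophilicity of 10.

10 ⇒ 9. Hydrogen is returned to C2 and C3. The five-membered ring has to enter the synthesis saturated at these carbons, because the cycloaddition partner offers only one C=C. The gain is a link between the indole and an indoline. The forward dehydrogenation must spare the C–Br bonds.

9 ⇒ 7, through 8. The N–CH3 bond is cut and the carbamate restored. An acylated nitrogen is needed upstream to keep the cyclic enamine stable, so the methyl group cannot be carried through the cycloaddition. The gain is an N-protected indoline. Acidolysis and reductive methylation must both leave aryl bromides alone and are run in one flask.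

7 ⇒ 6. Hydrogen is returned to C3a and C7a. This uncovers the cyclohexa-1,3-diene that is the retron of a cycloaddition followed by extrusion of the sulfonyl bridge. The benzene ring is thereby traced to a diene with sp3 ring-fusion carbons. The forward oxidation must be faster than elimination of nitrogen from C7a.

6 ⇒ 3 + 4, through 5. The bonds C3a–C4 and C7–C7a are cut. The C4–C7 unit with its two bromines is symmetric, so no orientation issue arises. Ring A is removed completely and two simple five-membered compounds remain, one of them commercial. The forward step requires the electron-poor diene to add to the electron-rich alkene faster than to itself, the sulfonyl bridge to leave, and neutral conditions throughout.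

3 ⇒ 1, through 2. The two S=O bonds are cut, which leads to a commercial thiophene. The forward oxidation needs a strong but neutral oxygen donor, because the ring is electron-poor and the sulfoxide stage must be passed quickly.

## Other disconnections considered

Alternative 1: The cut goes through N1–C2 and C3–C3a, so ring B is taken apart and a dibrominated benzene ring is kept.
- Forward step: 3,4-dibromoaniline A1 would be iodinated to 4,5-dibromo-2-iodoaniline A2, and A2 would be N-methylated to 4,5-dibromo-2-iodo-N-methylaniline A3. A Larock heteroannulation of A3 with N,N-dimethyl-3-(trimethylsilyl)prop-2-yn-1-amine A4 under Pd(OAc)2, LiCl and Na2CO3 in DMF would give the 2-silylgramine 1-[5,6-dibromo-1-methyl-2-(trimethylsilyl)indol-3-yl]-N,N-dimethylmethanamine A5. The sequence is oxidative addition of zerovalent palladium into C–I, syn insertion of the alkyne with silicon next to the metal, and C–N bond formation. Bromine-for-silicon exchange on A5 would give 13, and N-oxidation 14.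
- In its favour: it is convergent; ring B, the side chain and a placeholder for C2 arrive in one step. The ipso exchange at silicon of A5 fixes C2 more cleanly than the C–H bromination of step 7, and on that point it is the better plan. It needs about five steps from A1 against eight, so it is also better on step economy. Its dibromide pattern is bought with A1, which is equal in certainty to building it by cycloaddition.
- Against it here: zerovalent palladium must insert into the C–I bond of A3 and leave two C–Br bonds on the same ring untouched near 100 °C. The basic propargylic amine of A4 can occupy the metal. Clean mono-methylation of the electron-poor, hindered A2 needs a detour.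
- Comparison: the alternative rests on chemoselective steps at a metal, the chosen plan on a thermal pericyclic reaction with no metal near any C–Br bond. Structurally both deliver the C5/C6 dibromide free of isomers.

Alternative 2: The cut removes the C5–Br and C6–Br bonds from a preformed indole.
- Forward step: methyl 1H-indole-3-carboxylate A6 would be treated with two equivalents of Br2 in acetic acid to give methyl 5,6-dibromo-1H-indole-3-carboxylate A7. The ester deactivates ring B of A6 and steers both substitutions into C5 and C6. N-Methylation of A7 to methyl 5,6-dibromo-1-methylindole-3-carboxylate A8, saponification of A8 to 5,6-dibromo-1-methylindole-3-carboxylic acid A9 and decarboxylation of A9 would meet the chosen route at 10.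
- In its favour: A6 is a cheap starting material, the chemistry is ionic aromatic substitution throughout, no intermediate from A7 to A9 is fragile, and scale-up is easy. It would reach 10 in about four steps instead of five, so on step economy and on the robustness of the single operations it is the equal of the chosen plan or slightly better.
- Against it: the ester carbon of A7 and A8 is a control element that is thrown away. Using it as the side-chain carbon would call for hydride reduction beside C–Br bonds and would leave C2 to be brominated on a deactivated ring. The 5,6-selectivity depends on directing effects, so over- and under-brominated material has to be removed from A7. Decarboxylation of the electron-poor acid A9 needs heat.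
- Comparison: regiochemistry comes from substituent effects in an electrophilic substitution, against the symmetry of a diene in a ring construction. The endgame from 10 and its risks are the same in both plans.

Alternative 3: The cut removes the C2–Br bond and the C3–CH bond together and traces 13 to a lactam.
- Forward step: 5,6-dibromo-1-methylindolin-2-one A10 would be treated with DMF and POBr3 under Vilsmeier–Haack conditions. C3 of A10 attacks the bromomethyleneiminium carbon formed in the flask, the lactam oxygen is exchanged for bromine and ring B becomes aromatic in the iminium salt N,N-dimethyl-1-(2,5,6-tribromo-1-methylindol-3-yl)methaniminium bromide A11. NaBH4 added to the same flask would reduce the exocyclic C=N+ of A11 to give 1-(2,5,6-tribromo-1-methylindol-3-yl)-N,N-dimethylmethanamine A12, which is identical with 13.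
- In its favour: the C2 bromide and the complete side chain are set in one flask, and no gramine is exposed to an electrophilic bromine source. The main risk of step 7 is absent, and on that point it is the better plan. It also shortens the endgame by one step.
- Against it: A10 is not commercial, and a ring closure from A1 must choose between two ortho positions, so the 5,6-pattern is not secured by construction. Hydride can also add to C2 of A11 and expel bromide.
- Comparison: it is equal to the chosen plan in the final N-oxidation of A12. It gives no answer to how ring A gets its bromines, which is what the chosen plan addresses. The two can be combined, and the fallback for step 7 does so.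

Key step: step 2

Remark on the chemistry: the target is achiral; 5 and 6 are racemic and drawn as one enantiomer with cis ring fusion; for 5 the endo adduct is drawn, and the exo adduct would converge on the same 6.

Remark on the structures: in the cycloaddition C2 and C5 of the dioxide become C4 and C7 of the indole skeleton and its brominated C3 and C4 become C5 and C6; the SO2-bridged primary adduct 5 is listed as a non-isolated intermediate.

Remark on the precursor: the ene-carbamate is used as the commercial tert-butyl carbamate, whose nitrogen is a poor leaving group under neutral heating; care goes into handling (excess of 4, no acid or base, immediate oxidation of 6) and into running deprotection and N-methylation in one flask.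

## Route

Step 1
Reactants: 1 3,4-dibromothiophene
Product: 3 3,4-dibromothiophene 1,1-dioxide, via 3,4-dibromothiophene 1-oxide 2 (not isolated)
Conditions: dimethyldioxirane (3 equiv, ca. 0.08 M in acetone), CH2Cl2, 0 °C → rt, dark; concentrated below 25 °C and used at once
Reagents that add atoms: dimethyldioxirane, CC1(C)OO1
Why: Two successive electrophilic oxygen transfers to sulfur (sulfide to sulfoxide to sulfone) under neutral, anhydrous conditions; a dioxirane is chosen because the dibrominated ring is too electron-poor for ordinary peracids and because the reactive sulfoxide 2 must be oxidised on quickly before it can dimerise.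

Step 2
Reactants: 3 3,4-dibromothiophene 1,1-dioxide; 4 tert-butyl 2,3-dihydro-1H-pyrrole-1-carboxylate
Product: 6 tert-butyl cis-5,6-dibromo-2,3,3a,7a-tetrahydro-1H-indole-1-carboxylate (racemic), via SO2-bridged cycloadduct 5 (not isolated)
Conditions: 3 added over 4 h to 4 (3 equiv), toluene, 100 °C, argon sweep; excess 4 distilled off in vacuo below 40 °C
Reagents that add atoms: none
Why: An inverse-electron-demand Diels–Alder reaction: the low-lying LUMO of the cyclic diene sulfone 3 and the HOMO of the nitrogen-substituted alkene of 4 combine in a concerted, suprafacial [4+2] addition to the SO2-bridged tricycle 5, which at this temperature loses SO2 by a thermally allowed cheletropic extrusion and uncovers the 1,3-diene 6. The closest known reaction type is the cycloaddition of halogenated thiophene 1,1-dioxides with alkenes and enol ethers followed by loss of SO2. The six-membered carbocycle is closed intermolecularly as a [4+2] annulation across C4=C5 of the pyrroline, C3a–C4 and C7–C7a being formed in the same step. The two new stereocentres C3a and C7a come out cis because both bonds are made on one face of an alkene that the five-membered ring holds in the Z geometry; endo or exo approach only decides centres that leave with the bridge, and the product is racemic. No regiochemistry has to be controlled, since 3 is symmetric about the axis through sulfur and either orientation gives the same 6. The step needs chemoselectivity for the cross-reaction over self-dimerisation of 3 and over a second addition of 3 to 6, which slow addition of 3 to an excess of the electron-rich partner 4 should secure. It also needs 6 to keep its nitrogen, which the neutral medium (no acid, no base, SO2 swept out) should secure, because the C7a–N bond, anti to H-3a, is expelled only with such assistance.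

Step 3
Reactants: 6 tert-butyl cis-5,6-dibromo-2,3,3a,7a-tetrahydro-1H-indole-1-carboxylate
Product: 7 tert-butyl 5,6-dibromoindoline-1-carboxylate
Conditions: DDQ (1.1 equiv), toluene, 0 °C → rt, directly on freshly prepared 6
Reagents that add atoms: none
Why: Dehydrogenation of a cyclohexa-1,3-diene by a high-potential quinone: hydride abstraction from the allylic, nitrogen-bearing C7a–H gives a cation stabilised as a cyclohexadienyl and N-acyliminium ion, and loss of the C3a proton gives the benzene ring with the C7a–N bond intact; low temperature and immediate use of 6 keep the competing elimination of the carbamate nitrogen behind.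

Step 4
Reactants: 7 tert-butyl 5,6-dibromoindoline-1-carboxylate
Product: 9 5,6-dibromo-1-methylindoline, via 5,6-dibromoindoline 8 (not isolated)
Conditions: TFA, CH2Cl2, 0 °C → rt; evaporate; then 37% aq. HCHO, NaBH(OAc)3, ClCH2CH2Cl, rt
Reagents that add atoms: formaldehyde, C=O
Why: Acidolysis of the tert-butyl carbamate frees the indoline nitrogen, and reductive amination with formaldehyde (iminium formation, hydride delivery from the acetoxyborohydride) methylates it once only, since the tertiary amine cannot condense again; aryl bromides are inert to both reagents.

Step 5
Reactants: 9 5,6-dibromo-1-methylindoline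
Product: 10 5,6-dibromo-1-methylindole
Conditions: activated MnO2 (10 equiv), CH2Cl2, reflux
Reagents that add atoms: none
Why: Heterogeneous dehydrogenation of an N-alkylindoline at C2–C3, driven by formation of the aromatic pyrrole ring; MnO2 does not touch aryl bromides or the N-methyl group.

Step 6
Reactants: 10 5,6-dibromo-1-methylindole; 11 N,N-dimethylmethyleneiminium iodide (Eschenmoser's salt)
Product: 12 1-(5,6-dibromo-1-methylindol-3-yl)-N,N-dimethylmethanamine (5,6-dibromo-1-methylgramine)
Conditions: 11 (1.3 equiv), MeCN, rt → 50 °C; aq. NaOH work-up
Reagents that add atoms: none
Why: Mannich reaction: C3, the most nucleophilic position of the N-methylindole, attacks the preformed iminium ion and loss of the C3 proton restores the aromatic ring; the preformed salt compensates for the deactivation by the two bromines.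

Step 7
Reactants: 12 1-(5,6-dibromo-1-methylindol-3-yl)-N,N-dimethylmethanamine
Product: 13 1-(2,5,6-tribromo-1-methylindol-3-yl)-N,N-dimethylmethanamine
Conditions: TFA (2 equiv), then NBS (1.05 equiv), CH2Cl2, 0 °C → rt, dark; aq. Na2S2O3/NaHCO3
Reagents that add atoms: N-bromosuccinimide, O=C1CCC(=O)N1Br
Why: Electrophilic bromination of a 3-substituted N-alkylindole at C2 (attack at C3, shift of bromine to C2 and loss of the C2 proton, or direct attack at C2); protonation of the side-chain amine beforehand blocks N-bromination and the retro-Mannich expulsion of the aminomethyl group, and the dibrominated ring A is too deactivated to compete.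

Step 8
Reactants: 13 1-(2,5,6-tribromo-1-methylindol-3-yl)-N,N-dimethylmethanamine
Product: 14 N,N-dimethyl-1-(2,5,6-tribromo-1-methylindol-3-yl)methanamine N-oxide
Conditions: mCPBA (1.0 equiv), CH2Cl2, 0 °C; filtration through basic Al2O3, evaporation below 25 °C
Reagents that add atoms: 3-chloroperoxybenzoic acid, OOC(=O)c1cccc(Cl)c1
Why: Oxygen transfer from the peracid to the tertiary aliphatic amine, which is far more nucleophilic than the bromine-deactivated indole π system, gives the amine N-oxide; one equivalent at low temperature and a cold, non-acidic work-up avoid over-oxidation and Meisenheimer rearrangement.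

## Compound list

1 | 3,4-dibromothiophene | Brc1cscc1Br | starting material
2 | 3,4-dibromothiophene 1-oxide | O=S1C=C(Br)C(Br)=C1 | intermediate
3 | 3,4-dibromothiophene 1,1-dioxide | O=S1(=O)C=C(Br)C(Br)=C1 | intermediate
4 | tert-butyl 2,3-dihydro-1H-pyrrole-1-carboxylate | CC(C)(C)OC(=O)N1CCC=C1 | starting material
5 | tert-butyl 8,9-dibromo-10-thia-3-azatricyclo[5.2.1.0(2,6)]dec-8-ene-3-carboxylate 10,10-dioxide (endo adduct, racemic, one enantiomer drawn) | CC(C)(C)OC(=O)N1CC[C@@H]2[C@H]1[C@@H]1C(Br)=C(Br)[C@H]2S1(=O)=O | intermediate
6 | tert-butyl cis-5,6-dibromo-2,3,3a,7a-tetrahydro-1H-indole-1-carboxylate (racemic, one enantiomer drawn) | CC(C)(C)OC(=O)N1CC[C@H]2C=C(Br)C(Br)=C[C@@H]12 | intermediate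
7 | tert-butyl 5,6-dibromoindoline-1-carboxylate | CC(C)(C)OC(=O)N1CCc2cc(Br)c(Br)cc21 | intermediate
8 | 5,6-dibromoindoline | Brc1cc2c(cc1Br)NCC2 | intermediate
9 | 5,6-dibromo-1-methylindoline | CN1CCc2cc(Br)c(Br)cc21 | intermediate
10 | 5,6-dibromo-1-methylindole | Cn1ccc2cc(Br)c(Br)cc21 | intermediate
11 | N,N-dimethylmethyleneiminium iodide | C=[N+](C)C.[I-] | starting material
12 | 1-(5,6-dibromo-1-methylindol-3-yl)-N,N-dimethylmethanamine | Cn1cc(CN(C)C)c2cc(Br)c(Br)cc21 | intermediate
13 | 1-(2,5,6-tribromo-1-methylindol-3-yl)-N,N-dimethylmethanamine | Cn1c(Br)c(CN(C)C)c2cc(Br)c(Br)cc21 | intermediate
14 | N,N-dimethyl-1-(2,5,6-tribromo-1-methylindol-3-yl)methanamine N-oxide | Cn1c(Br)c(C[N+](C)(C)[O-])c2cc(Br)c(Br)cc21 | target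

## Step count and risk

Total step count: 8. Longest linear sequence: 8 steps (1 to 14; 4 and 11 are commercial and enter at steps 2 and 6).

Least certain steps:

Step 2 (key step). The most likely failure is self-dimerisation of 3, one molecule acting as diene and a second as dienophile, outrunning the cross-cycloaddition. A carbamate lowers the HOMO of the alkene compared with an enamine or enol ether, and the reaction needs heat. Acid formed from SO2 and traces of water can also oligomerise 4, and prolonged heating can expel nitrogen from 6.

The fallback gives up the cycloaddition and builds the indole by a Leimgruber–Batcho synthesis. It therefore sets out from none of the numbered compounds 1 to 9, which it bypasses, but from commercial 3,4-dibromotoluene F1, and it comes back to the route at 10. Nitration (HNO3, H2SO4, 0 °C) ortho to methyl and para to bromine should give 4,5-dibromo-2-nitrotoluene F2. Condensation with DMF dimethyl acetal (DMF, 110 °C) should give (E)-2-(4,5-dibromo-2-nitrophenyl)-N,N-dimethylethenamine F3. Reduction with Fe in acetic acid (80 °C, chosen to spare C–Br) closes the ring to 5,6-dibromo-1H-indole F4. Methylation (KOH, MeI, DMSO, rt) then gives 10.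

Step 3. The most likely failure is loss of the carbamate nitrogen by anti elimination across C3a–C7a, triggered by the acidic hydroquinone or by adventitious base and driven by aromatisation, competing with dehydrogenation. Consumption of the quinone by residual electron-rich 4 is a second possibility.

The fallback replaces oxidation by elimination and sets out from 4, coming back at 7. Bromination and dehydrobromination of 4 (NBS, CH2Cl2, −78 °C; then Et3N) should give tert-butyl 4-bromo-2,3-dihydro-1H-pyrrole-1-carboxylate F5. Heating F5 with 3 (toluene, 100 °C, solid NaHCO3) should give the bridged sulfone tert-butyl 6,8,9-tribromo-10-thia-3-azatricyclo[5.2.1.0(2,6)]dec-8-ene-3-carboxylate 10,10-dioxide F6. Loss of SO2 gives tert-butyl cis-3a,5,6-tribromo-2,3,3a,7a-tetrahydro-1H-indole-1-carboxylate F7. F7 has no hydrogen on C3a, so nitrogen cannot be eliminated, and loss of HBr across C3a–C7a is the only path to the arene, which is 7. The price is a more hindered and less electron-rich alkene, so the cycloaddition itself should be slower.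

Step 7. The most likely failure is attack of the electrophile at C3 followed by expulsion of the aminomethyl group as an iminium ion (ipso substitution) instead of migration of bromine to C2. Oxidation at nitrogen where protonation is incomplete, and radical bromination of the C3 methylene group, are further possibilities.

The fallback takes the C2 bromine from a lactam carbonyl, avoiding bromination of a gramine. It sets out from 10 and comes back at 13. Pyridinium tribromide (3 equiv, t-BuOH/H2O, rt) should give 3,3,5,6-tetrabromo-1-methylindolin-2-one F8. Zn in acetic acid (rt) removes the two C3 bromines to give 5,6-dibromo-1-methylindolin-2-one F9. Vilsmeier–Haack bromoformylation (POBr3, DMF, CHCl3, reflux; aqueous NaOAc) gives 2,5,6-tribromo-1-methyl-1H-indole-3-carbaldehyde F10. Reductive amination (Me2NH, NaBH(OAc)3, ClCH2CH2Cl, rt) gives 13.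

## Further compounds

F1 | step 2 | 3,4-dibromotoluene | Cc1ccc(Br)c(Br)c1
F2 | step 2 | 4,5-dibromo-2-nitrotoluene | Cc1cc(Br)c(Br)cc1[N+](=O)[O-]
F3 | step 2 | (E)-2-(4,5-dibromo-2-nitrophenyl)-N,N-dimethylethenamine | CN(C)/C=C/c1cc(Br)c(Br)cc1[N+](=O)[O-]
F4 | step 2 | 5,6-dibromo-1H-indole | Brc1cc2cc[nH]c2cc1Br
F5 | step 3 | tert-butyl 4-bromo-2,3-dihydro-1H-pyrrole-1-carboxylate | CC(C)(C)OC(=O)N1CCC(Br)=C1
F6 | step 3 | tert-butyl 6,8,9-tribromo-10-thia-3-azatricyclo[5.2.1.0(2,6)]dec-8-ene-3-carboxylate 10,10-dioxide (racemic, one enantiomer drawn) | CC(C)(C)OC(=O)N1CC[C@]2(Br)[C@H]1[C@@H]1C(Br)=C(Br)[C@H]2S1(=O)=O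
F7 | step 3 | tert-butyl cis-3a,5,6-tribromo-2,3,3a,7a-tetrahydro-1H-indole-1-carboxylate (racemic, one enantiomer drawn) | CC(C)(C)OC(=O)N1CC[C@@]2(Br)C=C(Br)C(Br)=C[C@@H]12
F8 | step 7 | 3,3,5,6-tetrabromo-1-methylindolin-2-one | CN1C(=O)C(Br)(Br)c2cc(Br)c(Br)cc21
F9 | step 7 | 5,6-dibromo-1-methylindolin-2-one | CN1C(=O)Cc2cc(Br)c(Br)cc21
F10 | step 7 | 2,5,6-tribromo-1-methyl-1H-indole-3-carbaldehyde | Cn1c(Br)c(C=O)c2cc(Br)c(Br)cc21
A1 | alternative 1 | 3,4-dibromoaniline | Nc1ccc(Br)c(Br)c1
A2 | alternative 1 | 4,5-dibromo-2-iodoaniline | Nc1cc(Br)c(Br)cc1I
A3 | alternative 1 | 4,5-dibromo-2-iodo-N-methylaniline | CNc1cc(Br)c(Br)cc1I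
A4 | alternative 1 | N,N-dimethyl-3-(trimethylsilyl)prop-2-yn-1-amine | CN(C)CC#C[Si](C)(C)C
A5 | alternative 1 | 1-[5,6-dibromo-1-methyl-2-(trimethylsilyl)indol-3-yl]-N,N-dimethylmethanamine | Cn1c([Si](C)(C)C)c(CN(C)C)c2cc(Br)c(Br)cc21
A6 | alternative 2 | methyl 1H-indole-3-carboxylate | COC(=O)c1c[nH]c2ccccc12
A7 | alternative 2 | methyl 5,6-dibromo-1H-indole-3-carboxylate | COC(=O)c1c[nH]c2cc(Br)c(Br)cc12
A8 | alternative 2 | methyl 5,6-dibromo-1-methylindole-3-carboxylate | COC(=O)c1cn(C)c2cc(Br)c(Br)cc12
A9 | alternative 2 | 5,6-dibromo-1-methylindole-3-carboxylic acid | OC(=O)c1cn(C)c2cc(Br)c(Br)cc12
A10 | alternative 3 | 5,6-dibromo-1-methylindolin-2-one | CN1C(=O)Cc2cc(Br)c(Br)cc21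
A11 | alternative 3 | N,N-dimethyl-1-(2,5,6-tribromo-1-methylindol-3-yl)methaniminium bromide | C[N+](C)=Cc1c(Br)n(C)c2cc(Br)c(Br)cc12.[Br-]
A12 | alternative 3 | 1-(2,5,6-tribromo-1-methylindol-3-yl)-N,N-dimethylmethanamine | Cn1c(Br)c(CN(C)C)c2cc(Br)c(Br)cc21
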